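## Analysis of the target

The target is a 2,3-dihydro-1-benzofuran (O1, C2, C3, C3a, C4–C7, C7a). Its fused benzene ring A carries a hydroxyl at C4 and a 2-(4-hydroxyphenyl)ethyl arm at C6; C2 bears a 2,4-dihydroxyphenyl group (ring B) and C3 a 3,5-dihydroxyphenyl group (ring C). The only stereocentres are C2 and C3, both S, with the two aryl groups on opposite faces of the five-membered ring (trans), which is also the more stable arrangement. All oxygens other than O1 are free phenols on resorcinol- or phloroglucinol-like rings, so the final compound is oxidation-prone and strongly nucleophilic at carbon, and the phenols must stay masked until the end. The C2–O1 bond is a benzylic aryl ether next to the ortho/para-oxygenated ring B and can ionise under acid, which puts C2 at risk (though the trans ring re-forms). C3 is doubly benzylic and has no such escape, so it holds the absolute configuration once set. The difficulty is that C2 and C3 carry only aryl groups and hydrogen, so there is no functional handle to relay stereochemistry and the absolute configuration must come from a catalyst acting during carbon–carbon bond formation. The strategy rests on one feature: without its two aryl groups, the O1–C2–C3–C3a unit with ring A is a flat benzofuran, and the target is what an anti addition of one aryl to C2 and one to C3 across the former C2=C3 bond would give.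

## Retrosynthetic reasoning

Target 16 is traced to its hexamethyl ether 15 by cutting six O–CH3 bonds. Methyl is chosen because it survives every reagent used before the last step and because the whole aromatic periphery can then be bought in methylated form. The price is one Lewis-acid step at the end that must strip six ethers without touching C3.

15 comes from boronic ester 14 by exchanging the C2–B bond for C2–H. Boron at C2 is the atom that drives the key step. Its removal must go with retention, so that hydrogen takes the face boron held, cis to the C3 aryl group.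

In 14 the C2–aryl and C3–aryl bonds are cut together. This leaves three flat, achiral pieces: benzofuran 8 (used as its 2-lithio derivative 12), aryl boronic ester 11 and aryl triflate 10, which meet in ate complex 13. Cutting here, and not at C2–O1, C2–C3 or C3–C3a, means no ring has to be closed, ring A arrives aromatic and correctly substituted, and both stereocentres form in one event under a chiral palladium catalyst. The forward reaction must join C2 to the aryl on boron and C3 to the aryl on palladium on opposite faces, select one face of C3, and outrun plain boron-to-palladium transfer.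

Triflate 10 is cut at its O–S bond to phenol 9.

Benzofuran 8 is cut at C2–C3 with loss of one carboxyl carbon, back to aryloxyacetic acid 7. The furan ring is then made by an intramolecular Perkin-type condensation onto an ortho aldehyde with decarboxylation, which leaves C2 and C3 unsubstituted as the key step requires. Acid 7 is cut at its O–CH2 bond (through ester 6) to salicylaldehyde 5.

5 is traced to 2,6-dimethoxybenzaldehyde 4 by one O–CH3 bond; the carbonyl group directs cleavage to an ortho ether and stops it after one. 4 is traced to bibenzyl 2 (through aryllithium 3) by cutting the ring–CHO bond. The position between the two methoxy groups of 2 is its most acidic site, so the carbon that becomes C3, the oxygen that becomes O1 and the C4 methoxy group are placed without isomers.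

2 is the hydrogenation product of stilbene 1, a catalogue compound that already holds every carbon of ring A and of the arm.

## Alternatives that were turned down

Alternative 1: Ring A is cut at C3a–C7a, C4–C5 and C6–C7. A ruthenium-catalysed (2+2+2) cycloaddition of the ynol-ether-tethered 1,6-diyne A2 with the terminal alkyne A3 would close the dihydrofuran and ring A together and give the C4-silylated dihydrobenzofuran A1.
- For: cyclotrimerisation of tethered diynes is an established reaction class, so on precedent for the reaction type it is stronger than the chosen key step. The tether fixes the ring fusion, the bulky silyl terminus should steer the arm to C6, and the cycloaddition does not touch the stereodiad.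
- Against: A2 must already contain both stereocentres, so the hard problem (an anti 1,2-diaryl unit of defined absolute configuration) is moved into an acyclic synthesis and not solved by the key step. A2 is an alkynyl ether of a secondary, electron-rich benzylic alcohol, a class prone to sigmatropic rearrangement and elimination near room temperature. A1 carries silicon where the target needs oxygen, so a C–Si to C–O exchange on a crowded, electron-rich ring is added before demethylation.
- Comparison: it is longer and its precursor is more fragile. The chosen route offers, in place of precedent, both stereocentres and both aryl–carbon bonds from flat, stable pieces in one step.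

Alternative 2: The C3–C3a bond is cut. The enantioenriched flavanone A5 would undergo oxidative ring contraction with a trivalent iodine oxidant under acidic acetal-forming conditions: the enol ether is attacked at the α-carbon and ring A migrates to that carbon, giving the dihydrobenzofuran ester A4.
- For: the rearrangement is known for flavanones and gives the trans 2-aryl-3-carboxylate directly. A5 is quickly assembled by aldol condensation and asymmetric oxa-Michael closure. On precedent this alternative is again stronger.
- Against: A4 has a methoxycarbonyl group at C3 where the target has ring C. Exchanging the ester for an aryl group (for example decarboxylative arylation through a C3 radical) costs several steps and resets C3 under substrate control only. The 2,4-dimethoxyphenyl group on C2 of A5 migrates better than ring A, so its 1,2-shift (the isoflavone pathway) competes with contraction. A5 can racemise by retro-oxa-Michael opening under the acid of the key step, and A4 can open the same way through its ester enolate.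
- Comparison: the chosen route puts ring C on C3 in the bond-forming step and never places a carbonyl group next to either stereocentre.

Alternative 3: The dihydrofuran is cut at O1–C2 and C2–C3. The chiral benzyl sulfonium ylide A8 (drawn with a C2-symmetric cyclic sulfide unit as an example; enantiomer chosen to give A6) would add to the arylidene carbon of the 2-arylidene cyclohexane-1,3-dione A7, and the enolate oxygen would then displace sulfur. This (4+1) annulation gives the tetrahydrobenzofuranone A6, whose six-membered ring is aromatised late.
- For: ylide annulation onto alkylidene 1,3-diones is a dependable route to trans-2,3-disubstituted dihydrofurans. Both aryl groups are in place after it, the pieces are simple, and the count to 15 could match or beat the chosen route. On ring formation it is the safer reaction.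
- Against: enantiocontrol rests on A8, a semi-stabilised ylide on an electron-rich benzylic carbon whose C–S bond ionises easily. Chirality transfer from sulfur through a betaine is less predictable than ligand control at palladium. Aromatising A6 must remove hydrogen from C5–C7 without dehydrogenating C2–C3, although loss of the two benzylic hydrogens there gives a fully aromatic benzofuran and is the easier oxidation.
- Comparison: the chosen route keeps ring A aromatic throughout, so no oxidation is run next to the stereodiad, and it offers catalyst control of absolute configuration in exchange for an unproven key step.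

Key step: step 7

Assumptions:
- The target SMILES is read as the (2S,3S) isomer, with the aryl groups at C2 and C3 trans.
- (E)-3,4',5-Trimethoxystilbene 1 (resveratrol trimethyl ether) is taken as a catalogue compound.
- The sense of induction of the ferrocenyl bisphosphine on this substrate class cannot be predicted with confidence. The (Sp,Sp) antipode is written; the antipode that leads to the (2S,3S) series (both are catalogue items) is to be fixed in a first run.

## Route

Step 1
Reactants: 1 1,3-dimethoxy-5-[(E)-2-(4-methoxyphenyl)ethenyl]benzene
Product: 2 1,3-dimethoxy-5-[2-(4-methoxyphenyl)ethyl]benzene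
Conditions: H2 (1 atm), 10% Pd/C, EtOAc, rt
Reagents that add atoms: none
Why: Heterogeneous catalytic hydrogenation of a stilbene C=C bond; aryl methyl ethers and the arene rings are inert at ambient pressure.

Step 2
Reactants: 2 1,3-dimethoxy-5-[2-(4-methoxyphenyl)ethyl]benzene
Product: 4 2,6-dimethoxy-4-[2-(4-methoxyphenyl)ethyl]benzaldehyde, via aryllithium 3 (not isolated)
Conditions: n-BuLi (1.1 equiv), THF, 0 °C → rt; DMF, 0 °C → rt; aq NH4Cl
Reagents that add atoms: N,N-dimethylformamide, CN(C)C=O
Why: Directed ortho-metalation: the ring position flanked by both methoxy groups is by far the most acidic C–H of 2, so lithiation should give 3 and not an anisole-ring or benzylic anion; formylation of 3 then places the aldehyde para to the arm.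

Step 3
Reactants: 4 2,6-dimethoxy-4-[2-(4-methoxyphenyl)ethyl]benzaldehyde
Product: 5 2-hydroxy-6-methoxy-4-[2-(4-methoxyphenyl)ethyl]benzaldehyde
Conditions: BCl3 (1.1 equiv), CH2Cl2, −78 → 0 °C; then H2O
Reagents that add atoms: none
Why: Chelation-controlled ether cleavage: boron bound to the carbonyl oxygen delivers chloride to the methyl of one ortho methoxy group through a six-membered array, and the boron chelate then no longer activates the second ortho ether or the remote anisole, so a single phenol should result.

Step 4
Reactants: 5 2-hydroxy-6-methoxy-4-[2-(4-methoxyphenyl)ethyl]benzaldehyde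
Product: 7 {2-formyl-3-methoxy-5-[2-(4-methoxyphenyl)ethyl]phenoxy}acetic acid, via ethyl ester 6 (not isolated)
Conditions: BrCH2CO2Et, K2CO3, DMF, 60 °C; then LiOH, THF–H2O, rt; aq HCl to pH 2
Reagents that add atoms: ethyl bromoacetate, CCOC(=O)CBr; lithium hydroxide, [Li+].[OH-]
Why: Williamson O-alkylation of the acidic salicylaldehyde phenol followed by saponification of the aryloxyacetate; the non-enolisable, electron-rich aldehyde should survive both at these temperatures.

Step 5
Reactants: 7 {2-formyl-3-methoxy-5-[2-(4-methoxyphenyl)ethyl]phenoxy}acetic acid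
Product: 8 4-methoxy-6-[2-(4-methoxyphenyl)ethyl]-1-benzofuran
Conditions: Ac2O, NaOAc, AcOH, reflux
Reagents that add atoms: none
Why: Intramolecular Perkin-type condensation of an (ortho-formylaryloxy)acetic acid: the activated acetic acid unit condenses onto the neighbouring aldehyde and the adduct loses CO2 and acetate, forming C2–C3 and an aromatic furan with C2 and C3 unsubstituted (classical benzofuran synthesis).

Step 6
Reactants: 9 3,5-dimethoxyphenol
Product: 10 3,5-dimethoxyphenyl trifluoromethanesulfonate
Conditions: Tf2O, pyridine, CH2Cl2, 0 °C
Reagents that add atoms: trifluoromethanesulfonic anhydride, O=S(=O)(OS(=O)(=O)C(F)(F)F)C(F)(F)F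
Why: O-Sulfonylation of a phenol; it provides a halide-free electrophile for palladium with a weakly coordinating leaving group.

Step 7
Reactants: 8 4-methoxy-6-[2-(4-methoxyphenyl)ethyl]-1-benzofuran; 11 2-(2,4-dimethoxyphenyl)-4,4,5,5-tetramethyl-1,3,2-dioxaborolane; 10 3,5-dimethoxyphenyl trifluoromethanesulfonate
Product: 14 2-[(2S,3S)-2-(2,4-dimethoxyphenyl)-3-(3,5-dimethoxyphenyl)-4-methoxy-6-[2-(4-methoxyphenyl)ethyl]-2,3-dihydro-1-benzofuran-2-yl]-4,4,5,5-tetramethyl-1,3,2-dioxaborolane, via 2-lithiobenzofuran 12 (not isolated), via lithium boron ate complex 13 (not isolated)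
Conditions: n-BuLi (1.0 equiv), THF, −78 °C; 11, −78 → 0 °C; then 10 (1.1 equiv), Pd(OAc)2 (5 mol %), (Sp,Sp)-1,1'-bis[bis(4-methoxy-3,5-dimethylphenyl)phosphino]-2,2'-bis[(R)-α-(dimethylamino)benzyl]ferrocene (MandyPhos type, 6 mol %), THF, 45–60 °C
Reagents that add atoms: none
Why: Proposed new method: oxidative addition of 10 to zerovalent palladium (generated from Pd(OAc)2 and the bisphosphine) should give a cationic divalent arylpalladium with triflate as a loosely bound counter-ion, which binds the electron-rich, enol-ether-like C2=C3 bond of ate complex 13 and thereby triggers a 1,2-shift of the 2,4-dimethoxyphenyl group from boron to C2 on the face opposite to the metal; the C3–palladium bond so formed is benzylic and reductively eliminates with retention to make the C3–aryl bond and return zerovalent palladium. The closest known reaction types are the palladium-catalysed enantioselective conjunctive cross-coupling of alkenylboron ate complexes with aryl triflates and the palladium-induced dearomative 1,2-boronate shift of indol-2-yl boron ate complexes with allyl electrophiles; new here is an aryl electrophile on a benzofuran-2-yl ate complex. No ring is closed: the furan ring gives up its aromaticity in exchange for the C2–aryl and C3–aryl bonds. C3 is controlled by the chiral bisphosphine, which has to place palladium on the Si face of C3 (ranking C2 > C3a > H) to give 3S; C2 is then controlled by C3 through the mechanism, because migration is anti to palladium and reductive elimination is retentive, so the two aryl groups end trans, boron ends cis to the C3 aryl, and C2 is S. The step needs chemoselectivity for the metallate shift over direct boron-to-palladium transfer, for which the chelating wide-bite-angle ligand (no free site for transmetalation), the halide-free ate complex (made by deprotonation) and the triflate leaving group are chosen. Regioselectivity is secured by the substrate: boron sits on C2, so only C2 can receive the migrating group, only the carbon ligand (not the pinacol oxygens) can migrate, and the fused ring A blocks the remote attack open to simple furans. The C3–palladium intermediate has no β-hydrogen (C2 is fully substituted, C3a is aromatic) and its β-oxygen O1 lies in the ring, out of reach of syn elimination, so the only inherent competitor of reductive elimination is loss of the cis β-boron.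

Step 8
Reactants: 14 2-[(2S,3S)-2-(2,4-dimethoxyphenyl)-3-(3,5-dimethoxyphenyl)-4-methoxy-6-[2-(4-methoxyphenyl)ethyl]-2,3-dihydro-1-benzofuran-2-yl]-4,4,5,5-tetramethyl-1,3,2-dioxaborolane
Product: 15 (2S,3S)-2-(2,4-dimethoxyphenyl)-3-(3,5-dimethoxyphenyl)-4-methoxy-6-[2-(4-methoxyphenyl)ethyl]-2,3-dihydro-1-benzofuran
Conditions: CsF (1.5 equiv), H2O (1.1–2 equiv), 1,4-dioxane, 45 °C
Reagents that add atoms: none
Why: Stereoretentive fluoride/water protodeboronation of a tertiary benzylic boronic ester: fluoride adds to boron and the C–B bond is protonated on the face boron occupied, so the new hydrogen at C2 should end cis to the C3 aryl group and the aryl groups stay trans (2S,3S). Methyl ethers and the dihydrofuran ring are inert to these conditions, and the trans isomer is also the thermodynamic one.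

Step 9
Reactants: 15 (2S,3S)-2-(2,4-dimethoxyphenyl)-3-(3,5-dimethoxyphenyl)-4-methoxy-6-[2-(4-methoxyphenyl)ethyl]-2,3-dihydro-1-benzofuran
Product: 16 4-[(2S,3S)-3-(3,5-dihydroxyphenyl)-4-hydroxy-6-[2-(4-hydroxyphenyl)ethyl]-2,3-dihydro-1-benzofuran-2-yl]benzene-1,3-diol
Conditions: BBr3 (12 equiv), CH2Cl2, −78 → 0 °C; then H2O, 0 °C
Reagents that add atoms: none
Why: Exhaustive Lewis-acid cleavage of aryl methyl ethers by bromide attack on each boron-complexed O–CH3. C3 has no acid-mediated epimerisation pathway short of proton loss, and any reversible ionisation of C2–O1 should re-close to the more stable trans ring (after demethylation the two oxygens ortho to C3a are equivalent, so closure by either gives the same compound), so the (2S,3S) configuration is expected to be kept.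

## Compound list

1 | 1,3-dimethoxy-5-[(E)-2-(4-methoxyphenyl)ethenyl]benzene | COc1ccc(/C=C/c2cc(OC)cc(OC)c2)cc1 | starting material
2 | 1,3-dimethoxy-5-[2-(4-methoxyphenyl)ethyl]benzene | COc1ccc(CCc2cc(OC)cc(OC)c2)cc1 | intermediate
3 | {2,6-dimethoxy-4-[2-(4-methoxyphenyl)ethyl]phenyl}lithium | [Li]c1c(OC)cc(CCc2ccc(OC)cc2)cc1OC | intermediate
4 | 2,6-dimethoxy-4-[2-(4-methoxyphenyl)ethyl]benzaldehyde | O=Cc1c(OC)cc(CCc2ccc(OC)cc2)cc1OC | intermediate
5 | 2-hydroxy-6-methoxy-4-[2-(4-methoxyphenyl)ethyl]benzaldehyde | O=Cc1c(O)cc(CCc2ccc(OC)cc2)cc1OC | intermediate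
6 | ethyl {2-formyl-3-methoxy-5-[2-(4-methoxyphenyl)ethyl]phenoxy}acetate | CCOC(=O)COc1cc(CCc2ccc(OC)cc2)cc(OC)c1C=O | intermediate
7 | {2-formyl-3-methoxy-5-[2-(4-methoxyphenyl)ethyl]phenoxy}acetic acid | OC(=O)COc1cc(CCc2ccc(OC)cc2)cc(OC)c1C=O | intermediate
8 | 4-methoxy-6-[2-(4-methoxyphenyl)ethyl]-1-benzofuran | COc1ccc(CCc2cc(OC)c3ccoc3c2)cc1 | intermediate
9 | 3,5-dimethoxyphenol | COc1cc(O)cc(OC)c1 | starting material
10 | 3,5-dimethoxyphenyl trifluoromethanesulfonate | COc1cc(OS(=O)(=O)C(F)(F)F)cc(OC)c1 | intermediate
11 | 2-(2,4-dimethoxyphenyl)-4,4,5,5-tetramethyl-1,3,2-dioxaborolane | COc1ccc(B2OC(C)(C)C(C)(C)O2)c(OC)c1 | starting material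
12 | {4-methoxy-6-[2-(4-methoxyphenyl)ethyl]-1-benzofuran-2-yl}lithium | [Li]c1cc2c(OC)cc(CCc3ccc(OC)cc3)cc2o1 | intermediate
13 | lithium 2-(2,4-dimethoxyphenyl)-2-{4-methoxy-6-[2-(4-methoxyphenyl)ethyl]-1-benzofuran-2-yl}-4,4,5,5-tetramethyl-1,3,2-dioxaborolan-2-uide | [Li+].COc1ccc(CCc2cc(OC)c3cc(oc3c2)[B-]2(OC(C)(C)C(C)(C)O2)c2ccc(OC)cc2OC)cc1 | intermediate
14 | 2-[(2S,3S)-2-(2,4-dimethoxyphenyl)-3-(3,5-dimethoxyphenyl)-4-methoxy-6-[2-(4-methoxyphenyl)ethyl]-2,3-dihydro-1-benzofuran-2-yl]-4,4,5,5-tetramethyl-1,3,2-dioxaborolane | COc1ccc(CCc2cc(OC)c3c(c2)O[C@](B2OC(C)(C)C(C)(C)O2)(c2ccc(OC)cc2OC)[C@H]3c2cc(OC)cc(OC)c2)cc1 | intermediate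
15 | (2S,3S)-2-(2,4-dimethoxyphenyl)-3-(3,5-dimethoxyphenyl)-4-methoxy-6-[2-(4-methoxyphenyl)ethyl]-2,3-dihydro-1-benzofuran | COc1ccc(CCc2cc(OC)c3c(c2)O[C@H](c2ccc(OC)cc2OC)[C@H]3c2cc(OC)cc(OC)c2)cc1 | intermediate
16 | 4-[(2S,3S)-3-(3,5-dihydroxyphenyl)-4-hydroxy-6-[2-(4-hydroxyphenyl)ethyl]-2,3-dihydro-1-benzofuran-2-yl]benzene-1,3-diol | Oc1ccc(CCc2cc(O)c3c(c2)O[C@H](c2ccc(O)cc2O)[C@H]3c2cc(O)cc(O)c2)cc1 | target

## Step count and least certain steps

Total step count: 9. Longest linear sequence: 8 steps (steps 1–5 and 7–9, from 1 to 16); step 6 is a one-step side branch.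

**Step 7 (key step, beyond known chemistry).**
- Most likely failure: direct boron-to-palladium transfer (biaryl and 2-arylbenzofuran formation) overtaking the metallate shift. The C3 site lies next to the C4 methoxy group, and C2 must accept an ortho-substituted aryl group to become fully substituted.
- Further risks: erosion of facial selectivity, since the ligand class was developed for open-chain alkenylboron ate complexes, and β-boron elimination from the C3–palladium intermediate.
- Fallback (known chemistry, enantioselective rhodium-carbene C–H insertion): it sets out from 5 and comes back at 15.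
  - Mitsunobu etherification of 5 with (2,4-dimethoxyphenyl)methanol (PPh3, DIAD, THF) would give the benzyl ether aldehyde F1.
  - Addition of 3,5-dimethoxyphenylmagnesium bromide would give the diaryl carbinol F2, which MnO2 would oxidise to the benzophenone F3.
  - Hydrazine hydrate (EtOH, AcOH, reflux; slow for this di-ortho-substituted ketone) would give the hydrazone F4.
  - MnO2 would oxidise F4 to the diaryldiazomethane F5, used without isolation.
  - Rh2(S-PTAD)4, dirhodium tetrakis[(S)-(1-adamantyl)(N-phthalimido)acetate] (or its antipode, whichever gives 3S), would convert F5 into a donor/donor carbene. This inserts into a benzylic O–CH2 C–H bond, closing C2–C3 and giving the cis-dihydrobenzofuran F6, (2R,3S).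
  - Brief treatment with CF3CO2H in CH2Cl2 at 0 °C would epimerise C2 through reversible ionisation of C2–O1 and deliver 15.

**Step 8.**
- Most likely failure: loss of configuration at C2 (protonation of a free benzylic anion on the face away from the C3 aryl group), or sluggish C–B cleavage, because the electron-rich ring B and the α-oxygen stabilise negative charge poorly.
- Fallback: it sets out from 14 and comes back at 15, with the C2 configuration set by thermodynamic control in place of stereospecific substitution. The C–B bond is cleaved without regard to configuration (n-Bu4NF·3H2O, toluene, 60 °C). The resulting mixture of 15 and its cis epimer F6 (the compound already described under step 7) is then equilibrated with CF3CO2H in CH2Cl2 at 0 °C to 15. C3 is not involved, so the enantiomeric purity set in step 7 is kept.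

**Step 9.**
- Most likely failure: ionisation of C2–O1 by the Lewis acid. This is harmless if the ring re-closes, but it can divert material by intermolecular Friedel–Crafts alkylation of the very electron-rich rings or by proton loss from C3, which would erase C3. Incomplete cleavage of six ethers is a second risk.
- Fallback: it sets out from 8 and comes back at 16, changing the protecting group from methyl to benzyl before the key step so that the last step is a neutral hydrogenolysis.
  - NaSEt in DMF at 140 °C (each ring of 8 carries a single methyl ether, so the thiolate SN2 cleavage can go to completion) would give the benzofuran diol F7.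
  - BnBr and K2CO3 in DMF would give the bis(benzyl ether) F8.
  - F8 would be taken through the conditions of steps 7 and 8 with the boronic ester 2-[2,4-bis(benzyloxy)phenyl]-4,4,5,5-tetramethyl-1,3,2-dioxaborolane F9 and the triflate 3,5-bis(benzyloxy)phenyl trifluoromethanesulfonate F10 (made as in step 6 from the corresponding phenol) in place of 11 and 10. This gives the hexabenzyl boronic ester F11 and then the hexabenzyl ether F12.
  - H2 over 10% Pd/C in EtOAc–MeOH, stopped after uptake of six equivalents so that the ring C2–O1 bond is spared, would give 16.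

**Step 5.**
- Most likely failure: the condensation stalling at the hindered, electron-rich aldehyde flanked by two alkoxy groups, or decarboxylation not keeping pace so that the 2-carboxylic acid accumulates.
- Fallback: it sets out from 5 and comes back at 8, separating ring closure from decarboxylation.
  - 5 with BrCH2CO2Et and K2CO3 in DMF at 130 °C (O-alkylation, aldol condensation and dehydration in one pot) would give the benzofuran ester F13.
  - NaOH in EtOH–H2O would give the benzofuran-2-carboxylic acid F14.
  - Copper powder in quinoline at 200 °C would decarboxylate F14 to 8.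

## Further compounds

F1 | step 7 | 2-[(2,4-dimethoxyphenyl)methoxy]-6-methoxy-4-[2-(4-methoxyphenyl)ethyl]benzaldehyde | O=Cc1c(OCc3ccc(OC)cc3OC)cc(CCc2ccc(OC)cc2)cc1OC
F2 | step 7 | (3,5-dimethoxyphenyl){2-[(2,4-dimethoxyphenyl)methoxy]-6-methoxy-4-[2-(4-methoxyphenyl)ethyl]phenyl}methanol (racemic) | OC(c1cc(OC)cc(OC)c1)c1c(OCc3ccc(OC)cc3OC)cc(CCc2ccc(OC)cc2)cc1OC
F3 | step 7 | (3,5-dimethoxyphenyl){2-[(2,4-dimethoxyphenyl)methoxy]-6-methoxy-4-[2-(4-methoxyphenyl)ethyl]phenyl}methanone | O=C(c1cc(OC)cc(OC)c1)c1c(OCc3ccc(OC)cc3OC)cc(CCc2ccc(OC)cc2)cc1OC
F4 | step 7 | hydrazone of (3,5-dimethoxyphenyl){2-[(2,4-dimethoxyphenyl)methoxy]-6-methoxy-4-[2-(4-methoxyphenyl)ethyl]phenyl}methanone | NN=C(c1cc(OC)cc(OC)c1)c1c(OCc3ccc(OC)cc3OC)cc(CCc2ccc(OC)cc2)cc1OC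
F5 | step 7 | 2-[diazo(3,5-dimethoxyphenyl)methyl]-1-[(2,4-dimethoxyphenyl)methoxy]-3-methoxy-5-[2-(4-methoxyphenyl)ethyl]benzene | [N-]=[N+]=C(c1cc(OC)cc(OC)c1)c1c(OCc3ccc(OC)cc3OC)cc(CCc2ccc(OC)cc2)cc1OC
F6 | step 7 | (2R,3S)-2-(2,4-dimethoxyphenyl)-3-(3,5-dimethoxyphenyl)-4-methoxy-6-[2-(4-methoxyphenyl)ethyl]-2,3-dihydro-1-benzofuran (cis; also the epimer met in the fallback to step 8) | COc1ccc(CCc2cc(OC)c3c(c2)O[C@@H](c2ccc(OC)cc2OC)[C@H]3c2cc(OC)cc(OC)c2)cc1
F7 | step 9 | 6-[2-(4-hydroxyphenyl)ethyl]-1-benzofuran-4-ol | Oc1ccc(CCc2cc(O)c3ccoc3c2)cc1
F8 | step 9 | 4-(benzyloxy)-6-{2-[4-(benzyloxy)phenyl]ethyl}-1-benzofuran | c1ccccc1COc1ccc(CCc2cc(OCc3ccccc3)c3ccoc3c2)cc1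
F9 | step 9 | 2-[2,4-bis(benzyloxy)phenyl]-4,4,5,5-tetramethyl-1,3,2-dioxaborolane | CC1(C)OB(OC1(C)C)c1ccc(OCc2ccccc2)cc1OCc1ccccc1
F10 | step 9 | 3,5-bis(benzyloxy)phenyl trifluoromethanesulfonate | FC(F)(F)S(=O)(=O)Oc1cc(OCc2ccccc2)cc(OCc2ccccc2)c1
F11 | step 9 | 2-[(2S,3S)-4-(benzyloxy)-6-{2-[4-(benzyloxy)phenyl]ethyl}-2-[2,4-bis(benzyloxy)phenyl]-3-[3,5-bis(benzyloxy)phenyl]-2,3-dihydro-1-benzofuran-2-yl]-4,4,5,5-tetramethyl-1,3,2-dioxaborolane | c1ccccc1COc1ccc(CCc2cc(OCc3ccccc3)c3c(c2)O[C@](B2OC(C)(C)C(C)(C)O2)(c2ccc(OCc4ccccc4)cc2OCc2ccccc2)[C@H]3c2cc(OCc3ccccc3)cc(OCc3ccccc3)c2)cc1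
F12 | step 9 | (2S,3S)-4-(benzyloxy)-6-{2-[4-(benzyloxy)phenyl]ethyl}-2-[2,4-bis(benzyloxy)phenyl]-3-[3,5-bis(benzyloxy)phenyl]-2,3-dihydro-1-benzofuran | c1ccccc1COc1ccc(CCc2cc(OCc3ccccc3)c3c(c2)O[C@H](c2ccc(OCc4ccccc4)cc2OCc2ccccc2)[C@H]3c2cc(OCc3ccccc3)cc(OCc3ccccc3)c2)cc1
F13 | step 5 | ethyl 4-methoxy-6-[2-(4-methoxyphenyl)ethyl]-1-benzofuran-2-carboxylate | CCOC(=O)c1cc2c(OC)cc(CCc3ccc(OC)cc3)cc2o1
F14 | step 5 | 4-methoxy-6-[2-(4-methoxyphenyl)ethyl]-1-benzofuran-2-carboxylic acid | OC(=O)c1cc2c(OC)cc(CCc3ccc(OC)cc3)cc2o1
A1 | alternative 1 | [(2S,3S)-2-(2,4-dimethoxyphenyl)-3-(3,5-dimethoxyphenyl)-6-[2-(4-methoxyphenyl)ethyl]-2,3-dihydro-1-benzofuran-4-yl]trimethylsilane | COc1ccc(CCc2cc([Si](C)(C)C)c3c(c2)O[C@H](c2ccc(OC)cc2OC)[C@H]3c2cc(OC)cc(OC)c2)cc1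
A2 | alternative 1 | [(3S,4S)-4-(2,4-dimethoxyphenyl)-3-(3,5-dimethoxyphenyl)-4-(ethynyloxy)but-1-yn-1-yl]trimethylsilane | C#CO[C@H](c1ccc(OC)cc1OC)[C@H](C#C[Si](C)(C)C)c1cc(OC)cc(OC)c1
A3 | alternative 1 | 1-(but-3-yn-1-yl)-4-methoxybenzene | C#CCCc1ccc(OC)cc1
A4 | alternative 2 | methyl (2S,3S)-2-(2,4-dimethoxyphenyl)-4-methoxy-6-[2-(4-methoxyphenyl)ethyl]-2,3-dihydro-1-benzofuran-3-carboxylate | COc1ccc(CCc2cc(OC)c3c(c2)O[C@H](c2ccc(OC)cc2OC)[C@H]3C(=O)OC)cc1
A5 | alternative 2 | (2S)-2-(2,4-dimethoxyphenyl)-5-methoxy-7-[2-(4-methoxyphenyl)ethyl]-2,3-dihydro-4H-chromen-4-one | COc1ccc(CCc2cc(OC)c3c(c2)O[C@H](c2ccc(OC)cc2OC)CC3=O)cc1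
A6 | alternative 3 | (2S,3S)-2-(2,4-dimethoxyphenyl)-3-(3,5-dimethoxyphenyl)-6-[2-(4-methoxyphenyl)ethyl]-3,5,6,7-tetrahydro-1-benzofuran-4(2H)-one (C6 epimers) | COc1ccc(CCC2CC(=O)C3=C(C2)O[C@H](c2ccc(OC)cc2OC)[C@H]3c2cc(OC)cc(OC)c2)cc1
A7 | alternative 3 | 2-[(3,5-dimethoxyphenyl)methylidene]-5-[2-(4-methoxyphenyl)ethyl]cyclohexane-1,3-dione | COc1ccc(CCC2CC(=O)C(=Cc3cc(OC)cc(OC)c3)C(=O)C2)cc1
A8 | alternative 3 | trans-2,5-dimethylthiolan-1-ium-1-yl (2,4-dimethoxyphenyl)methanide (example of the chiral ylide; one enantiomer, whose configuration the SMILES omits) | CC1CCC(C)[S+]1[CH-]c1ccc(OC)cc1OC
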